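**Retrosynthetic overview**

1. The target is a 2,3-trans flavanonol 3-methyl ether (flavanone numbering: O1, C2, C3, C4, C4a). The last step removes three benzyl groups and the one methyl group that lies peri to the C4 carbonyl (5-OMe).
2. Ring C is cut at C4–C4a (Friedel–Crafts acylation by a C4 acid) and at O1–C2 (SN2 displacement at the benzylic carbon by a ring A phenoxide, with inversion). Ring A enters as 4-benzyloxy-3,5-dimethoxyphenol, whose two ortho positions are equivalent, so the acylation has no regiochemical choice.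
3. Feature used: C2 and C3 are neighbouring oxygen-bearing stereocentres attached to the acyl carbon C4. C2, C3 and C4 are therefore stored in a cis-3-methoxy-4-aryl-oxetan-2-one, whose alkyl C–O bond marks where O1 enters.
4. The oxetanone comes from methoxyketene and the benzyl-protected ring B aldehyde by an alkaloid/LiClO4-catalysed [2+2] that forms C2–C3.
5. Ring order: rings A and B are bought as arenes; the sacrificial four-membered lactone is made first and opened; ring C is closed last.

Key step: step 2

Remark: O-trimethylsilylquinine is assigned to the (3R,4S) lactone by analogy with the sense it is expected to show with alkyl-substituted ketenes. This assignment must be checked on the first batch of the lactone; if the antipode forms, the quinidine-derived pseudoenantiomer takes its place with nothing else changed.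

**Step 1**
Reactants: 1 2,3-dihydroxy-4-methoxybenzaldehyde
Product: 2 2,3-bis(benzyloxy)-4-methoxybenzaldehyde
Conditions: BnBr, K2CO3, DMF, 60 °C
Reagents that add atoms: benzyl bromide, BrCc1ccccc1
Why: Williamson ether synthesis; both phenols are O-alkylated (the 2-OH, hydrogen-bonded to the formyl group, needs the warm polar medium) and the aldehyde is untouched.

**Step 2**
Reactants: 2 2,3-bis(benzyloxy)-4-methoxybenzaldehyde; 3 methoxyacetyl chloride
Product: 5 (3R,4S)-4-[2,3-bis(benzyloxy)-4-methoxyphenyl]-3-methoxyoxetan-2-one, via methoxyketene 4 (not isolated)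
Conditions: O-trimethylsilylquinine (20 mol %), LiClO4 (2 equiv), i-Pr2NEt, CH2Cl2/Et2O, −78 → −40 °C, 3 added slowly; cold filtration through neutral silica
Reagents that add atoms: none
Why: i-Pr2NEt converts 3 into methoxyketene 4, which the quinuclidine nitrogen of the catalyst captures as a (Z)-ammonium enolate; aldol addition to the aldehyde, activated by Li+ held between the formyl oxygen and the 2-benzyloxy oxygen, forms the bond that becomes C2–C3, and the lithium aldolate then displaces the catalyst from the acylammonium carbon to close the oxetanone (4-exo-trig). The closest known reaction is the cinchona alkaloid/LiClO4 co-catalysed acyl halide–aldehyde cyclocondensation to cis-3,4-disubstituted β-lactones; an alkoxyketene paired with an electron-rich aryl aldehyde lies at the edge of its demonstrated scope. The methoxy-bearing carbon (R) is set by the alkaloid, whose quinoline ring blocks one face of the bound enolate; the benzylic carbon (S) follows from the closed, lithium-bridged chair transition state with the aryl group pseudo-equatorial, which gives the cis lactone. Both enantio- and cis-selectivity are required, because the later inversion at the benzylic carbon turns cis into the 2,3-trans target; slow addition of 3 keeps free ketene low (less dimer, less uncatalysed background), and the chelating ortho-benzyloxy group offsets the deactivation of the aldehyde by its para-methoxy group. The α-methoxy group and the lactone carbonyl withdraw electron density from the benzylic carbon, which should hold back ionisation and loss of CO2 from 5 during a cold, non-acidic work-up.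

**Step 3**
Reactants: 6 syringaldehyde
Product: 7 4-(benzyloxy)-3,5-dimethoxybenzaldehyde
Conditions: BnBr, K2CO3, DMF, 50 °C
Reagents that add atoms: benzyl bromide, BrCc1ccccc1
Why: Williamson ether synthesis on the only free phenol; the benzyl group marks the oxygen that becomes the 6-OH and keeps ring A symmetrical.

**Step 4**
Reactants: 7 4-(benzyloxy)-3,5-dimethoxybenzaldehyde
Product: 9 4-(benzyloxy)-3,5-dimethoxyphenol, via aryl formate 8 (not isolated)
Conditions: mCPBA, CH2Cl2, 0 °C → rt; then K2CO3 (cat.), MeOH, rt
Reagents that add atoms: 3-chloroperoxybenzoic acid (mCPBA), O=C(OO)c1cccc(Cl)c1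
Why: Baeyer–Villiger (Dakin-type) oxidation; the electron-rich aryl group migrates in preference to hydrogen to give the formate, which methanolysis converts into the phenol without touching the ethers.

**Step 5**
Reactants: 5 (3R,4S)-4-[2,3-bis(benzyloxy)-4-methoxyphenyl]-3-methoxyoxetan-2-one; 9 4-(benzyloxy)-3,5-dimethoxyphenol
Product: 11 (2R,3R)-3-[2,3-bis(benzyloxy)-4-methoxyphenyl]-3-[4-(benzyloxy)-3,5-dimethoxyphenoxy]-2-methoxypropanoic acid, via sodium phenoxide 10 (not isolated)
Conditions: 9, NaH, DMF, 0 °C; then 5, 0 °C → rt; dilute aq. HCl work-up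
Reagents that add atoms: none
Why: SN2 ring opening of a β-lactone by alkyl–oxygen cleavage (carboxylate leaving group, strain release), a known mode for phenoxides; attack at the benzylic carbon brings in the ring A oxygen with inversion and turns the cis lactone into the (2R,3R) acid, while addition at the acyl carbon only gives an aryl ester that can close back to the lactone, and DMF favours O- over C-alkylation.

**Step 6**
Reactants: 11 (2R,3R)-3-[2,3-bis(benzyloxy)-4-methoxyphenyl]-3-[4-(benzyloxy)-3,5-dimethoxyphenoxy]-2-methoxypropanoic acid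
Product: 13 (2R,3R)-6-(benzyloxy)-2-[2,3-bis(benzyloxy)-4-methoxyphenyl]-3,5,7-trimethoxy-2,3-dihydro-4H-chromen-4-one, via mixed anhydride 12 (not isolated)
Conditions: (CF3CO)2O, CH2Cl2, 0 °C → rt
Reagents that add atoms: none
Why: Intramolecular Friedel–Crafts acylation through the mixed trifluoroacetic anhydride; the carbon attacked is ortho to O1 and ortho and para to the two methoxy groups, the two ortho positions of ring A are equivalent so only one chromanone can form, six-membered closure onto this phloroglucinol-type ring should outrun indanone formation on ring B, and neither stereocentre takes part.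

**Step 7**
Reactants: 13 (2R,3R)-6-(benzyloxy)-2-[2,3-bis(benzyloxy)-4-methoxyphenyl]-3,5,7-trimethoxy-2,3-dihydro-4H-chromen-4-one
Product: 14 (2R,3R)-2-(2,3-dihydroxy-4-methoxyphenyl)-5,6-dihydroxy-3,7-dimethoxy-2,3-dihydro-4H-chromen-4-one (CNP0075602.1)
Conditions: BCl3, C6HMe5, CH2Cl2, −78 → 0 °C; degassed aq. work-up under argon
Reagents that add atoms: none
Why: Lewis-acid ether cleavage; BCl3 removes the three aryl benzyl groups at low temperature (pentamethylbenzene traps the benzyl cations) and, through a six-membered chelate with the C4 carbonyl, the peri 5-methyl group as chloromethane, while the 7-, 4'- and aliphatic 3-methoxy groups have no such chelate and should survive at or below 0 °C, and no bond to C2 or C3 is broken.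

**Compound list**

1 | 2,3-dihydroxy-4-methoxybenzaldehyde | COc1ccc(C=O)c(O)c1O | starting material
2 | 2,3-bis(benzyloxy)-4-methoxybenzaldehyde | COc1ccc(C=O)c(OCc2ccccc2)c1OCc1ccccc1 | intermediate
3 | methoxyacetyl chloride | COCC(Cl)=O | starting material
4 | methoxyketene | COC=C=O | intermediate (not isolated)
5 | (3R,4S)-4-[2,3-bis(benzyloxy)-4-methoxyphenyl]-3-methoxyoxetan-2-one | COc1ccc([C@@H]2OC(=O)[C@@H]2OC)c(OCc2ccccc2)c1OCc1ccccc1 | intermediate
6 | syringaldehyde (4-hydroxy-3,5-dimethoxybenzaldehyde) | COc1cc(C=O)cc(OC)c1O | starting material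
7 | 4-(benzyloxy)-3,5-dimethoxybenzaldehyde | COc1cc(C=O)cc(OC)c1OCc1ccccc1 | intermediate
8 | 4-(benzyloxy)-3,5-dimethoxyphenyl formate | COc1cc(OC=O)cc(OC)c1OCc1ccccc1 | intermediate (not isolated)
9 | 4-(benzyloxy)-3,5-dimethoxyphenol | COc1cc(O)cc(OC)c1OCc1ccccc1 | intermediate
10 | sodium 4-(benzyloxy)-3,5-dimethoxyphenoxide | [Na+].[O-]c1cc(OC)c(OCc2ccccc2)c(OC)c1 | intermediate (not isolated)
11 | (2R,3R)-3-[2,3-bis(benzyloxy)-4-methoxyphenyl]-3-[4-(benzyloxy)-3,5-dimethoxyphenoxy]-2-methoxypropanoic acid | COc1ccc([C@@H](Oc2cc(OC)c(OCc3ccccc3)c(OC)c2)[C@@H](OC)C(O)=O)c(OCc2ccccc2)c1OCc1ccccc1 | intermediate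
12 | mixed anhydride of 11 with trifluoroacetic acid | COc1ccc([C@@H](Oc2cc(OC)c(OCc3ccccc3)c(OC)c2)[C@@H](OC)C(=O)OC(=O)C(F)(F)F)c(OCc2ccccc2)c1OCc1ccccc1 | intermediate (not isolated)
13 | (2R,3R)-6-(benzyloxy)-2-[2,3-bis(benzyloxy)-4-methoxyphenyl]-3,5,7-trimethoxy-2,3-dihydro-4H-chromen-4-one | COc1ccc([C@H]2Oc3cc(OC)c(OCc4ccccc4)c(OC)c3C(=O)[C@@H]2OC)c(OCc2ccccc2)c1OCc1ccccc1 | intermediate
14 | (2R,3R)-2-(2,3-dihydroxy-4-methoxyphenyl)-5,6-dihydroxy-3,7-dimethoxy-2,3-dihydro-4H-chromen-4-one | COc1ccc([C@H]2Oc3cc(OC)c(O)c(O)c3C(=O)[C@@H]2OC)c(O)c1O | target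

**Step count and risks**

Total steps: 7. Longest linear sequence: 5 steps (1 → 2 → 5 → 11 → 13 → 14, or equally 6 → 7 → 9 → 11 → 13 → 14).

**Step 2 (most likely to fail).** The ammonium enolate may add too slowly to the deactivated, ortho-substituted aldehyde. Ketene oligomerisation and the uncatalysed pathway would then take over, giving low conversion and eroded enantio- and cis-selectivity. The electron-rich benzylic C–O bond of the lactone may also ionise on isolation, with loss of CO2.

The fallback sets out from 2 and 3 and returns at 5; it replaces catalyst control by a stoichiometric auxiliary. Acid chloride 3 acylates lithiated (R)-4-benzyloxazolidin-2-one (n-BuLi, THF, −78 °C) to give (R)-4-benzyl-3-(methoxyacetyl)oxazolidin-2-one F1. Bu2BOTf and i-Pr2NEt (CH2Cl2, −78 °C) convert it into the dibutylboron (Z)-enolate F2. Evans syn-aldol addition of this enolate to 2 (−78 → 0 °C, work-up with H2O2 and pH 7 buffer) should give the syn adduct (R)-4-benzyl-3-[(2R,3S)-3-[2,3-bis(benzyloxy)-4-methoxyphenyl]-3-hydroxy-2-methoxypropanoyl]oxazolidin-2-one F3. LiOH/H2O2 (THF/H2O, 0 °C) removes the auxiliary to give the hydroxy acid (2R,3S)-3-[2,3-bis(benzyloxy)-4-methoxyphenyl]-3-hydroxy-2-methoxypropanoic acid F4. Carboxyl activation (PhSO2Cl, pyridine, 0 °C) then closes the lactone with retention at both centres (syn acid to cis lactone) and gives 5.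

**Step 5.** The ambident phenoxide may alkylate on carbon, or act as a base (epimerisation at the methoxy-bearing carbon, elimination). The benzylic C–O bond may also ionise before it is displaced, so that inversion is incomplete or CO2 is lost. Incomplete inversion would appear after step 6 as the cis diastereomer, not as a loss of ee, as long as the methoxy-bearing carbon holds.

The fallback sets out from 5 and returns at 11; it forms O1–C2 on an open-chain alcohol without free phenoxide. Methanolysis of 5 at the acyl carbon (MeOH, cat. K2CO3, 0 °C) gives methyl (2R,3S)-3-[2,3-bis(benzyloxy)-4-methoxyphenyl]-3-hydroxy-2-methoxypropanoate F5 with both centres retained. A Mitsunobu reaction of F5 with phenol 9 (PPh3, DIAD, toluene, 0 °C) forms the aryl ether with inversion at the benzylic carbon, giving methyl (2R,3R)-3-[2,3-bis(benzyloxy)-4-methoxyphenyl]-3-[4-(benzyloxy)-3,5-dimethoxyphenoxy]-2-methoxypropanoate F6. LiOH (THF/H2O, 0 °C) followed by aqueous acid gives 11.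

**Step 6.** The activated α-methoxy acid may lose CO through acylium character. Trifluoroacetic acid may ionise the electron-rich benzylic aryl ether (cleavage, or scrambling at C2). Acylation may also occur on ring B (indanone) or by the reagent itself (trifluoroacetylation of ring A).

The fallback sets out from 9 and 5 and returns at 13; it is a Parham cyclisation, which fixes the site on ring A by a halogen and needs no acid. NBS (CH2Cl2, −78 °C) brominates 9 at one of its two equivalent ortho positions to give 4-(benzyloxy)-2-bromo-3,5-dimethoxyphenol F7. NaH (DMF, 0 °C) gives its sodium phenoxide F8, which opens 5 as in step 5 to give (2R,3R)-3-[2,3-bis(benzyloxy)-4-methoxyphenyl]-3-[4-(benzyloxy)-2-bromo-3,5-dimethoxyphenoxy]-2-methoxypropanoic acid F9. MeNH(OMe)·HCl, EDC·HCl, HOBt and i-Pr2NEt (CH2Cl2) give the Weinreb amide F10. t-BuLi (2 equiv, THF, −100 → −78 °C) effects bromine–lithium exchange to the aryllithium F11, which attacks the amide carbonyl in a six-membered closure; the chelated tetrahedral intermediate collapses on work-up to 13.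

**Further compounds**

F1 | step 2 | (R)-4-benzyl-3-(methoxyacetyl)oxazolidin-2-one | COCC(=O)N1[C@H](Cc2ccccc2)COC1=O
F2 | step 2 | dibutylboron (Z)-enolate of F1, (R)-4-benzyl-3-[(Z)-1-(dibutylboranyloxy)-2-methoxyethenyl]oxazolidin-2-one | CCCCB(CCCC)O/C(=C\OC)N1[C@H](Cc2ccccc2)COC1=O
F3 | step 2 | (R)-4-benzyl-3-[(2R,3S)-3-[2,3-bis(benzyloxy)-4-methoxyphenyl]-3-hydroxy-2-methoxypropanoyl]oxazolidin-2-one | COc1ccc([C@H](O)[C@@H](OC)C(=O)N2[C@H](Cc3ccccc3)COC2=O)c(OCc2ccccc2)c1OCc1ccccc1
F4 | step 2 | (2R,3S)-3-[2,3-bis(benzyloxy)-4-methoxyphenyl]-3-hydroxy-2-methoxypropanoic acid | COc1ccc([C@H](O)[C@@H](OC)C(O)=O)c(OCc2ccccc2)c1OCc1ccccc1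
F5 | step 5 | methyl (2R,3S)-3-[2,3-bis(benzyloxy)-4-methoxyphenyl]-3-hydroxy-2-methoxypropanoate | COc1ccc([C@H](O)[C@@H](OC)C(=O)OC)c(OCc2ccccc2)c1OCc1ccccc1
F6 | step 5 | methyl (2R,3R)-3-[2,3-bis(benzyloxy)-4-methoxyphenyl]-3-[4-(benzyloxy)-3,5-dimethoxyphenoxy]-2-methoxypropanoate | COc1ccc([C@@H](Oc2cc(OC)c(OCc3ccccc3)c(OC)c2)[C@@H](OC)C(=O)OC)c(OCc2ccccc2)c1OCc1ccccc1
F7 | step 6 | 4-(benzyloxy)-2-bromo-3,5-dimethoxyphenol | COc1cc(O)c(Br)c(OC)c1OCc1ccccc1
F8 | step 6 | sodium 4-(benzyloxy)-2-bromo-3,5-dimethoxyphenoxide | [Na+].[O-]c1cc(OC)c(OCc2ccccc2)c(OC)c1Br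
F9 | step 6 | (2R,3R)-3-[2,3-bis(benzyloxy)-4-methoxyphenyl]-3-[4-(benzyloxy)-2-bromo-3,5-dimethoxyphenoxy]-2-methoxypropanoic acid | COc1ccc([C@@H](Oc2cc(OC)c(OCc3ccccc3)c(OC)c2Br)[C@@H](OC)C(O)=O)c(OCc2ccccc2)c1OCc1ccccc1
F10 | step 6 | (2R,3R)-3-[2,3-bis(benzyloxy)-4-methoxyphenyl]-3-[4-(benzyloxy)-2-bromo-3,5-dimethoxyphenoxy]-N,2-dimethoxy-N-methylpropanamide | COc1ccc([C@@H](Oc2cc(OC)c(OCc3ccccc3)c(OC)c2Br)[C@@H](OC)C(=O)N(C)OC)c(OCc2ccccc2)c1OCc1ccccc1
F11 | step 6 | aryllithium from F10 (lithium in place of bromine) | COc1ccc([C@@H](Oc2cc(OC)c(OCc3ccccc3)c(OC)c2[Li])[C@@H](OC)C(=O)N(C)OC)c(OCc2ccccc2)c1OCc1ccccc1
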